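**Assumption:** I take the SMILES literally. C1' is R, and the exocyclic Br is cis to C4–Br and trans to the ring O, so the alkene is 5E. This is the contra-thermodynamic isomer, so the route is designed to deliver it stereospecifically.

## Retrosynthetic overview
1. Target ⇒ O-acetylation of the (R,5E)-hydroxy lactone. The only ring is formed second to last, by anti 5-exo-dig bromolactonisation of an open-chain enynoic acid, which sets 5E.
2. Enynoic acid ⇒ Pd alkoxycarbonylation of an alkenyl C–I bond. The lactone C2 comes from CO, and the ester ends up cis to the alkyne.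
3. C1' stereocentre ⇒ CBS reduction of an α-iodo enone.
4. Tetrasubstituted C3=C4(Br) alkene ⇒ anti I–Br addition to a diynone. The future carbinol carbon, not the ester, activates the alkyne, so anti addition places Br cis to C1'.
5. Diynone ⇒ bis(trimethylsilyl)butadiyne + butanoyl chloride.

## Route

**Step 1**
Reactants: 1, 1,4-bis(trimethylsilyl)buta-1,3-diyne; 2, butanoyl chloride
Product: 3, 8-(trimethylsilyl)octa-5,7-diyn-4-one
Conditions: AlCl3 (1.1 equiv), CH2Cl2, 0 °C, 1 h; cold 1 M HCl
Reagents that add atoms: butanoyl chloride (2), CCCC(=O)Cl
Why: This is a Friedel–Crafts-type acylative ipso-desilylation of an alkynylsilane via a β-silyl-stabilised cation, and it stops at monoacylation because the diynone product is deactivated.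

**Step 2**
Reactants: 3; 4, iodine monobromide
Product: 5, (5E)-6-bromo-5-iodo-8-(trimethylsilyl)oct-5-en-7-yn-4-one (I trans to Br; Br cis to the acyl carbon; I cis to the alkynyl group)
Conditions: IBr (1.05 equiv), n-Bu4NBr (1.0 equiv), CH2Cl2, −40 → 0 °C, dark; aq Na2S2O3
Reagents that add atoms: iodine monobromide (4), BrI
Why: Proposed new method: site-selective anti iodobromination of a silyl-capped conjugated diynone, in which bromide (as IBr2⁻) attacks the ynone β-carbon C6 while I⁺ goes to the α-carbon C5 (the only polarity-matched pair) in a termolecular anti addition that gives the E isomer, also the less strained one; the distal Me3Si–C≡C is deactivated toward I⁺ by conjugation and silicon shields C8 against 1,6-attack; the closest known reaction type is anti iodochlorination/iodobromination of alkynoates and ynones to (E)-β-halo-α-iodo enoates and enones.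

**Step 3**
Reactants: 5
Product: 6, (4R,5E)-6-bromo-5-iodo-8-(trimethylsilyl)oct-5-en-7-yn-4-ol
Conditions: (S)-Me-CBS (20 mol %), catecholborane (1.8 equiv), toluene, −78 → −40 °C; MeOH, then aq NaHCO3
Reagents that add atoms: none
Why: In this Corey–Bakshi–Shibata reduction the α-iodoalkenyl group is the large substituent and n-propyl the small one (the α-halo-enone case), so (S)-CBS delivers hydride in the same sense as acetophenone → (R)-alcohol and gives 4R; catecholborane at low temperature leaves C–I, C–Br and the silylalkyne intact.

**Step 4**
Reactants: 6; 7, carbon monoxide; 8, 2-(trimethylsilyl)ethanol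
Product: 9, 2-(trimethylsilyl)ethyl (2E)-3-bromo-2-[(1R)-1-hydroxybutyl]-5-(trimethylsilyl)pent-2-en-4-ynoate (ester cis to alkynyl; Br cis to C1')
Conditions: PdCl2(PPh3)2 (5 mol %), CO (1–3 atm), Me3SiCH2CH2OH (5 equiv), i-Pr2NEt (2 equiv), DMF, 45 °C, dark
Reagents that add atoms: carbon monoxide (7), [C-]#[O+]; 2-(trimethylsilyl)ethanol (8), C[Si](C)(C)CCO
Why: This Pd(0) alkoxycarbonylation (Heck carbonylation) of an alkenyl iodide adds selectively to C–I over C–Br with retention of geometry, CO insertion outruns β-bromide loss as in selective couplings of (E)-1-bromo-2-iodoalkenes, and the excess primary alcohol outcompetes β-lactone closure.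

**Step 5**
Reactants: 9
Product: 10, (2E)-3-bromo-2-[(1R)-1-hydroxybutyl]pent-2-en-4-ynoic acid
Conditions: TBAF (3 equiv), THF, 0 °C → rt; cold pH 3 work-up; used crude
Reagents that add atoms: none
Why: Fluoride fragments the 2-silylethyl ester (loss of ethylene and Me3SiF) and protodesilylates the alkynylsilane in one operation, without hydroxide or alkoxide that could displace the vinylic bromide.

**Step 6** (ring formation)
Reactants: 10; 11, N-bromosuccinimide
Product: 12, (5E)-4-bromo-5-(bromomethylidene)-3-[(1R)-1-hydroxybutyl]furan-2(5H)-one
Conditions: NBS (1.05 equiv), KHCO3 (1.1 equiv), n-Bu4NOH (10 mol %), CH2Cl2/H2O, 0 °C → rt, dark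
Reagents that add atoms: N-bromosuccinimide (11), O=C1CCC(=O)N1Br
Why: In this halo-enol-lactonisation (electrophilic 5-exo-dig bromolactonisation) the carboxylate attacks the internal, Markovnikov alkyne carbon anti to the Br⁺-activated terminus, so O and Br end up trans (5E, Br syn to C4–Br); the C1' hydroxyl lies trans to the alkyne and cannot compete.

**Step 7**
Reactants: 12; 13, acetic anhydride
Product: 14, acetoxyfimbrolide, (1R)-1-[(5E)-4-bromo-5-(bromomethylidene)-2-oxo-2,5-dihydrofuran-3-yl]butyl acetate
Conditions: Ac2O (1.5 equiv), Sc(OTf)3 (2 mol %), MeCN, −20 → 0 °C, dark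
Reagents that add atoms: acetic anhydride (13), CC(=O)OC(C)=O
Why: This Lewis-acid-catalysed O-acylation does not break the C1'–O bond, so R is retained, and avoiding pyridine or DMAP prevents addition–elimination at C4/C6 that would erode the E geometry.

## Compound list
1 | 1,4-bis(trimethylsilyl)buta-1,3-diyne | C[Si](C)(C)C#CC#C[Si](C)(C)C | starting material
2 | butanoyl chloride | CCCC(=O)Cl | starting material
3 | 8-(trimethylsilyl)octa-5,7-diyn-4-one | CCCC(=O)C#CC#C[Si](C)(C)C | intermediate
4 | iodine monobromide | BrI | starting material (reagent)
5 | (5E)-6-bromo-5-iodo-8-(trimethylsilyl)oct-5-en-7-yn-4-one | CCCC(=O)/C(I)=C(\Br)C#C[Si](C)(C)C | intermediate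
6 | (4R,5E)-6-bromo-5-iodo-8-(trimethylsilyl)oct-5-en-7-yn-4-ol | CCC[C@@H](O)/C(I)=C(\Br)C#C[Si](C)(C)C | intermediate
7 | carbon monoxide | [C-]#[O+] | starting material (reagent)
8 | 2-(trimethylsilyl)ethanol | C[Si](C)(C)CCO | starting material (reagent)
9 | 2-(trimethylsilyl)ethyl (2E)-3-bromo-2-[(1R)-1-hydroxybutyl]-5-(trimethylsilyl)pent-2-en-4-ynoate | CCC[C@@H](O)/C(C(=O)OCC[Si](C)(C)C)=C(\Br)C#C[Si](C)(C)C | intermediate
10 | (2E)-3-bromo-2-[(1R)-1-hydroxybutyl]pent-2-en-4-ynoic acid | CCC[C@@H](O)/C(C(=O)O)=C(\Br)C#C | intermediate
11 | N-bromosuccinimide | O=C1CCC(=O)N1Br | starting material (reagent)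
12 | (5E)-4-bromo-5-(bromomethylidene)-3-[(1R)-1-hydroxybutyl]furan-2(5H)-one | CCC[C@@H](O)C1=C(Br)/C(=C\Br)OC1=O | intermediate
13 | acetic anhydride | CC(=O)OC(C)=O | starting material (reagent)
14 | acetoxyfimbrolide, (1'R,5E) | CCC[C@@H](OC(C)=O)C1=C(Br)/C(=C\Br)OC1=O | target

## Summary
**Total steps:** 7 (steps 5 and 6 can be telescoped).
**Longest linear sequence:** 7.

**Steps most likely to fail, each with a fallback**
1. **Step 2.** The risks are attack at the silyl alkyne, 1,6-addition, or ipso-iodination.
   - Fallback: take the second alkyne out of this step.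
   - Acylate bis(trimethylsilyl)acetylene with 2, then convert to 1-bromohex-1-yn-3-one with NBS/AgNO3.
   - Add IBr to give the 1,1-dibromo-2-iodo enone, which has no competing alkyne and no alkene geometry to control.
   - Carry out the CBS reduction and the carbonylation as above.
   - Install the alkyne by a sterically controlled mono-Sonogashira coupling with TMS-acetylene at the Br trans to the branched carbinol (cis to the ester).
2. **Step 4.** The risks are β-bromide elimination from the alkenyl-Pd species and over-carbonylation at the activated C–Br of the product.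
   - Fallback: bring in C2 as an electrophile instead of through Pd.
   - Run the bromide addition to 3 as a halo-aldol (MgBr2 or TiBr4 with formaldehyde), which follows the same anti rule and gives the α-hydroxymethyl-β-bromo enynone.
   - Reduce the ketone by CBS.
   - Oxidise the primary allylic alcohol selectively to the acid (TEMPO/PhI(OAc)2, then Pinnick).
3. **Step 6.** The risks are a sluggish reaction of the electron-poor alkyne and leakage of E to Z.
   - Fallback: keep the alkynyl silicon and cleave only the ester.
   - Close the ring by Ag(I)-catalysed 5-exo-dig lactonisation to the (Z)-silylmethylidene lactone (Si syn to O).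
   - Add Br2 (anti) and eliminate Me3SiBr (anti). This bromodesilylation proceeds with net inversion and gives the same 5E bromide.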